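Readings and results come from a simulation for substances that don't exist, noise included.

At early times the amber run shows how the substrate is shared out, but our question concerns the last few percent of it.

common to all: gas 1.6 mM (held)
- amber: substrate 30 mM; run made earlier
- flask: substrate 20 mM; time 4.0 d

- amber (time / h: target / %, side product A / %): 2.50: 4.4, 19.4; 6.00: 10.0, 38.9; 12.0: 17.3, 56.9; 20.0: 25.4, 65.6

(standard deviation of a reading: 0.5 percentage points)

1. at 4.0 d, what has stopped the reaction, if anything has (all of the substrate has reacted / it is still moving / forward and back rates have come level)
2. amount of target at 4.0 d, in percent of the substrate charged
3. amount of side product A at 4.0 d, in percent of the substrate charged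
4. amount of side product B at 4.0 d, in percent of the substrate charged
5. amount of target if the flask were left three thousand times as long, in percent of the substrate charged

- in percentages every species weighs as the substrate in it: one side product B counts as two
- at the start none of partner is dissolved
- candidate steps: substrate + partner -> target; substrate -> side product A; 2 substrate -> side product B; partner -> decomposed reagent; gas <-> partner
- the reaction counts as stopped when no species that holds the substrate changes by six tenths of a point or more over the second half of the time

We turn the question round. For this flask to count as still moving at 4.0 d, at least 0.600 points of substrate must stand at half that time. A pseudo-first-order tail leaves that much if its time constant reaches 9.38 h.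

The amber readings give a time constant to hold against this. The gap 100 minus target minus side product A counts substrate plus side product B, so it overstates the substrate. It falls from 25.8% at 12.0 h to 9.00% at 20.0 h. That reads as 7.60 h: this tail time constant τ, the time the late gap needs to shrink by a factor e, is what we carry.

It lies below the line, but not by much. Side product A by itself, read from the first amber reading, gives 11.4 h, which is longer than the line, so the margin rests on the target step. This flask charges less substrate than amber under the same gas, so we keep τ. It leaves 0.181% at half time, and we expect the substrate to be gone.

The forecast says the same of the end: all of the substrate has reacted, with 35.5% target, 62% side product A, 2.5% side product B and 35.5% target after the long wait, of which it says: “All steps are irreversible towards substrate, so waiting longer adds nothing.”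

    substrate + partner → target (k = 1.90 L mol⁻¹ min⁻¹)
    substrate → side product A (k = 0.00150 min⁻¹)
    2 substrate → side product B (k = 0.00210 L mol⁻¹ min⁻¹)
    partner → decomposed reagent (k = 8.70 × 10⁻⁴ min⁻¹)
    gas ⇌ partner, rate k5*(csat - [partner]) (kL = 0.00680 min⁻¹)

The flask gives all of the substrate has reacted, with 34.4% target, 63.7% side product A, 1.95% side product B and 34.4% target after the long wait. Its substrate stands at 0% at 2.00 d. Between 54.9% at 0.200 d and 4.76% at 0.800 d that substrate falls with a time constant of 5.89 h, shorter than τ and a factor 1.59 below the line. Carried to the neighbour flask with 34 mM of substrate, τ fits 12.6 time constants into 4.0 d, and that flask ends with 0% of its substrate left.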